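**Retrosynthetic overview**
1. Target 13 ⇐ epoxy alcohol 12 (last angelate); 12 ⇐ dienol 11 by hydroxyl-directed syn-epoxidation of the prenyl alkene.
2. 11 ⇐ enal 9 + prenyl bromide 10: the C3′–C4′ bond is made by a blue-light titanocene radical prenylation that also sets C3′ (key step).
3. 9 ⇐ diangelate 8 by allylic oxidation of the isopropenyl methyl; 8 ⇐ diol 6 + angelic acid 7.
4. 6 ⇐ (S)-carvone 1 by nucleophilic epoxidation, α′-hydroxylation and hydroxyl-directed ketone reduction.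
5. Ring order: carbocycle bought in 1 → ring oxirane (step 1) → side-chain oxirane (step 7).

Locants used: ring atoms follow the 7-oxabicyclo[4.1.0]heptane names (C1 = methyl-bearing oxirane carbon, C2 and C3 = oxygenated carbons, C4 = side-chain carbon, C5 = CH2, C6 = oxirane CH); side chain is C1′ (=CH2), C2′, C3′ (carbinol), C4′.

**Step 1**
Reactants: 1 (S)-(+)-carvone, (5S)-2-methyl-5-(prop-1-en-2-yl)cyclohex-2-en-1-one
Product: 2 (1S,4S,6S)-1-methyl-4-(prop-1-en-2-yl)-7-oxabicyclo[4.1.0]heptan-2-one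
Conditions: 30% H2O2, NaOH (aq, cat.), MeOH, 0 °C
Reagents that add atoms: hydrogen peroxide, OO
Why: Weitz–Scheffer nucleophilic epoxidation touches only the enone, and hydroperoxide adds to the face anti to the isopropenyl group, so the oxirane (C1, C6) is set trans to it by the bought stereocentre.

**Step 2**
Reactants: 2 (1S,4S,6S)-1-methyl-4-(prop-1-en-2-yl)-7-oxabicyclo[4.1.0]heptan-2-one
Product: 4 (1S,3R,4R,6S)-3-hydroxy-1-methyl-4-(prop-1-en-2-yl)-7-oxabicyclo[4.1.0]heptan-2-one, via sodium enolate 3 (not isolated)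
Conditions: NaN(SiMe3)2, THF, −78 °C; then racemic 3-phenyl-2-(phenylsulfonyl)oxaziridine, −78 °C; AcOH
Reagents that add atoms: 3-phenyl-2-(phenylsulfonyl)oxaziridine, O=S(=O)(N1OC1c1ccccc1)c1ccccc1
Why: Enolisation is possible only toward the CH2 (the other α-carbon is quaternary), and Davis-type enolate hydroxylation occurs anti to the adjacent isopropenyl group, setting C3 (R) trans to it.

**Step 3**
Reactants: 4 (1S,3R,4R,6S)-3-hydroxy-1-methyl-4-(prop-1-en-2-yl)-7-oxabicyclo[4.1.0]heptan-2-one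
Product: 6 (1R,2S,3R,4R,6S)-1-methyl-4-(prop-1-en-2-yl)-7-oxabicyclo[4.1.0]heptane-2,3-diol, via alkoxyborohydride 5 (not isolated)
Conditions: Me4NBH(OAc)3, MeCN/AcOH, −30 °C
Reagents that add atoms: none
Why: Saksena–Evans hydroxyl-directed reduction: the reagent does not reduce ketones intermolecularly but exchanges onto the C3–OH and delivers hydride to the ketone face syn to that oxygen, giving the trans-diequatorial diol with C2–OH anti to the oxirane oxygen (C2 S).

**Step 4**
Reactants: 6 (1R,2S,3R,4R,6S)-1-methyl-4-(prop-1-en-2-yl)-7-oxabicyclo[4.1.0]heptane-2,3-diol; 7 angelic acid, (2Z)-2-methylbut-2-enoic acid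
Product: 8 (1S,2S,3R,4R,6S)-1-methyl-4-(prop-1-en-2-yl)-7-oxabicyclo[4.1.0]heptane-2,3-diyl bis[(2Z)-2-methylbut-2-enoate]
Conditions: 7, 2,4,6-Cl3C6H2COCl, Et3N, toluene, 25 °C, filter; then 6, toluene, 80 °C
Reagents that add atoms: angelic acid 7, C/C=C(/C)C(=O)O
Why: Yamaguchi-type mixed-anhydride esterification without a nucleophilic catalyst acylates both secondary alcohols at the less hindered angeloyl carbonyl and keeps the Z geometry; no stereocentre is touched.

**Step 5**
Reactants: 8 (1S,2S,3R,4R,6S)-1-methyl-4-(prop-1-en-2-yl)-7-oxabicyclo[4.1.0]heptane-2,3-diyl bis[(2Z)-2-methylbut-2-enoate]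
Product: 9 (1S,2S,3R,4R,6S)-1-methyl-4-(3-oxoprop-1-en-2-yl)-7-oxabicyclo[4.1.0]heptane-2,3-diyl bis[(2Z)-2-methylbut-2-enoate]
Conditions: SeO2 (1.2 equiv), pyridine (0.5 equiv), 1,4-dioxane, 80 °C
Reagents that add atoms: selenium dioxide, O=[Se]=O
Why: Riley allylic oxidation (ene reaction then 2,3-shift) attacks the isopropenyl methyl rather than the ring methine and goes on to the 2-substituted acrolein, while the electron-poor angelate alkenes react far more slowly.

**Step 6**
Reactants: 9 (1S,2S,3R,4R,6S)-1-methyl-4-(3-oxoprop-1-en-2-yl)-7-oxabicyclo[4.1.0]heptane-2,3-diyl bis[(2Z)-2-methylbut-2-enoate]; 10 prenyl bromide, 1-bromo-3-methylbut-2-ene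
Product: 11 (1S,2S,3R,4R,6S)-4-[(3S)-3-hydroxy-6-methylhepta-1,5-dien-2-yl]-1-methyl-7-oxabicyclo[4.1.0]heptane-2,3-diyl bis[(2Z)-2-methylbut-2-enoate]
Conditions: Cp2TiCl2 (10 mol %), 3DPAFIPN (3 mol %), Hantzsch ester (2 equiv), 2,4,6-collidine (1.5 equiv), THF, 456 nm LEDs, 25 °C
Reagents that add atoms: prenyl bromide 10, CC(C)=CCBr
Why: Proposed new method: photoredox-driven titanocene radical α-prenylation of an α-branched 2-alkylacrolein with remote substrate control — the excited dye and Hantzsch ester keep Cp2TiCl2 reduced to trivalent Cp2TiCl, which turns prenyl bromide into the prenyl radical and binds the aldehyde as a ketyl-like complex, so C–C coupling occurs at the carbonyl carbon through the unsubstituted CH2 terminus of the radical (linear adduct, no conjugate addition), and with C4–H eclipsing the C2′=C1′ bond and the enal s-trans the equatorial C3 angelate screens one carbonyl face so the radical enters from the C5-methylene side to give 3′S; the closest known reaction type is the titanocene-catalysed Barbier allylation and α-prenylation of simple conjugated aldehydes (Mn or photoredox turnover), not yet shown on such enals or with 1,4-stereoinduction.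

**Step 7**
Reactants: 11 (1S,2S,3R,4R,6S)-4-[(3S)-3-hydroxy-6-methylhepta-1,5-dien-2-yl]-1-methyl-7-oxabicyclo[4.1.0]heptane-2,3-diyl bis[(2Z)-2-methylbut-2-enoate]
Product: 12 (1S,2S,3R,4R,6S)-4-{(3S)-4-[(2R)-3,3-dimethyloxiran-2-yl]-3-hydroxybut-1-en-2-yl}-1-methyl-7-oxabicyclo[4.1.0]heptane-2,3-diyl bis[(2Z)-2-methylbut-2-enoate]
Conditions: Mo(CO)6 (5 mol %), t-BuOOH (1.1 equiv, decane), Na2HPO4, benzene, 60 °C
Reagents that add atoms: tert-butyl hydroperoxide, CC(C)(C)OO
Why: Hydroxyl-directed molybdenum/alkyl hydroperoxide epoxidation: with molybdenum a homoallylic alkoxide delivers oxygen at least as fast as an allylic one and the trisubstituted alkene is much more nucleophilic than the 1,1-disubstituted one, and the chair-like metal-alkoxide transition state with the C3′ substituent equatorial gives the 1,3-syn epoxy alcohol (oxirane carbon R).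

**Step 8**
Reactants: 12 (1S,2S,3R,4R,6S)-4-{(3S)-4-[(2R)-3,3-dimethyloxiran-2-yl]-3-hydroxybut-1-en-2-yl}-1-methyl-7-oxabicyclo[4.1.0]heptane-2,3-diyl bis[(2Z)-2-methylbut-2-enoate]; 7 angelic acid
Product: 13 (1S,2S,3R,4R,6S)-4-{(3S)-4-[(2R)-3,3-dimethyloxiran-2-yl]-3-{[(2Z)-2-methylbut-2-enoyl]oxy}but-1-en-2-yl}-1-methyl-7-oxabicyclo[4.1.0]heptane-2,3-diyl bis[(2Z)-2-methylbut-2-enoate] (CNP0258231.1)
Conditions: 7, 2,4,6-Cl3C6H2COCl, Et3N, toluene, 25 °C, filter; then 12, toluene, 70 °C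
Reagents that add atoms: angelic acid 7, C/C=C(/C)C(=O)O
Why: The same base-only mixed-anhydride esterification acylates the remaining allylic alcohol with retention at C3′ and without Z-to-E isomerisation, and it removes the hydroxyl that could otherwise attack the new oxirane.

**Compound list**
1 | (S)-(+)-carvone | C=C(C)[C@H]1CC=C(C)C(=O)C1 | starting material
2 | (1S,4S,6S)-1-methyl-4-(prop-1-en-2-yl)-7-oxabicyclo[4.1.0]heptan-2-one | C=C(C)[C@H]1C[C@@H]2O[C@]2(C)C(=O)C1 | intermediate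
3 | sodium (1S,4S,6S)-1-methyl-4-(prop-1-en-2-yl)-7-oxabicyclo[4.1.0]hept-2-en-2-olate | C=C(C)[C@H]1C[C@@H]2O[C@]2(C)C([O-])=C1.[Na+] | intermediate
4 | (1S,3R,4R,6S)-3-hydroxy-1-methyl-4-(prop-1-en-2-yl)-7-oxabicyclo[4.1.0]heptan-2-one | C=C(C)[C@H]1C[C@@H]2O[C@]2(C)C(=O)[C@@H]1O | intermediate
5 | tetramethylammonium diacetoxy(hydrido)borate bound through O-3 of 4 | C=C(C)[C@H]1C[C@@H]2O[C@]2(C)C(=O)[C@@H]1O[BH-](OC(C)=O)OC(C)=O.C[N+](C)(C)C | intermediate
6 | (1R,2S,3R,4R,6S)-1-methyl-4-(prop-1-en-2-yl)-7-oxabicyclo[4.1.0]heptane-2,3-diol | C=C(C)[C@H]1C[C@@H]2O[C@]2(C)[C@@H](O)[C@@H]1O | intermediate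
7 | angelic acid, (2Z)-2-methylbut-2-enoic acid | C/C=C(/C)C(=O)O | starting material
8 | (1S,2S,3R,4R,6S)-1-methyl-4-(prop-1-en-2-yl)-7-oxabicyclo[4.1.0]heptane-2,3-diyl bis[(2Z)-2-methylbut-2-enoate] | C=C(C)[C@H]1C[C@@H]2O[C@]2(C)[C@@H](OC(=O)/C(C)=C\C)[C@@H]1OC(=O)/C(C)=C\C | intermediate
9 | (1S,2S,3R,4R,6S)-1-methyl-4-(3-oxoprop-1-en-2-yl)-7-oxabicyclo[4.1.0]heptane-2,3-diyl bis[(2Z)-2-methylbut-2-enoate] | C=C(C=O)[C@H]1C[C@@H]2O[C@]2(C)[C@@H](OC(=O)/C(C)=C\C)[C@@H]1OC(=O)/C(C)=C\C | intermediate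
10 | prenyl bromide, 1-bromo-3-methylbut-2-ene | CC(C)=CCBr | starting material
11 | (1S,2S,3R,4R,6S)-4-[(3S)-3-hydroxy-6-methylhepta-1,5-dien-2-yl]-1-methyl-7-oxabicyclo[4.1.0]heptane-2,3-diyl bis[(2Z)-2-methylbut-2-enoate] | C=C([C@H](CC=C(C)C)O)[C@H]1C[C@@H]2O[C@]2(C)[C@@H](OC(=O)/C(C)=C\C)[C@@H]1OC(=O)/C(C)=C\C | intermediate
12 | (1S,2S,3R,4R,6S)-4-{(3S)-4-[(2R)-3,3-dimethyloxiran-2-yl]-3-hydroxybut-1-en-2-yl}-1-methyl-7-oxabicyclo[4.1.0]heptane-2,3-diyl bis[(2Z)-2-methylbut-2-enoate] | C=C([C@H](C[C@H]1OC1(C)C)O)[C@H]1C[C@@H]2O[C@]2(C)[C@@H](OC(=O)/C(C)=C\C)[C@@H]1OC(=O)/C(C)=C\C | intermediate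
13 | CNP0258231.1, tris-angelate of 12 | C=C([C@H](C[C@H]1OC1(C)C)OC(=O)/C(C)=C\C)[C@H]1C[C@@H]2O[C@]2(C)[C@@H](OC(=O)/C(C)=C\C)[C@@H]1OC(=O)/C(C)=C\C | target

**Totals**
Total steps: 8. Longest linear sequence: 8 steps, from (S)-carvone 1.

**Three steps most likely to fail**

Step 6 (the new step). Risks: low or reversed facial selectivity at C3′, branched instead of linear prenyl adduct, pinacol coupling of the enal, and oxirane opening by trivalent titanium. Fallback with known chemistry, setting out from 9 and coming back at 11: thermal allylboration of 9 with 2-(2-methylbut-3-en-2-yl)-4,4,5,5-tetramethyl-1,3,2-dioxaborolane in toluene at 60 °C goes through a closed six-membered transition state and bonds at the unsubstituted allyl terminus, so it gives the linear prenyl carbinol 11 together with its C3′ epimer, the (3′R)-alcohol F2. After chromatographic separation, F2 is inverted by Mitsunobu esterification (4-nitrobenzoic acid, PPh3, DIAD, THF, 0 °C) to the (3′S)-4-nitrobenzoate F3, and K2CO3 in MeOH at 0 °C removes the activated aryl ester in preference to the hindered angelates to return 11.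

Step 7. Risks: undirected epoxidation eroding the C2″ ratio, epoxidation of the allylic C2′=C1′ alkene, and cyclisation of the 3,4-epoxy alcohol to a tetrahydrofuran. Fallback, setting out from 11 and coming back at 12: acylation with Boc2O and NaN(SiMe3)2 in THF at −78 °C gives the tert-butyl carbonate F4. IBr in toluene at −85 °C (Bartlett–Smith iodocarbonate cyclisation) closes the carbonate oxygen onto the prenyl alkene to give the cis-4,6-disubstituted cyclic iodocarbonate F5, which fixes the 1,3-syn relation. K2CO3 in MeOH at 0 °C then cleaves the carbonate and closes the oxirane by displacement of the tertiary iodide, with retention at the oxirane CH, to give 12.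

Step 5. Risks: incomplete oxidation (stopping at the allylic alcohol), acid-induced opening of the oxirane, and selenium-promoted Z-to-E isomerisation of the angelates. Fallback, setting out from 8 and coming back at 9: ene-type chlorination of the isopropenyl group with Ca(OCl)2 and CO2 in CH2Cl2/H2O at 0 °C gives the allylic chloride F1, which is oxidised with Me3NO in DMSO at 25 °C (N-oxide variant of the Kornblum oxidation) to enal 9.

**Further compounds**
F1 | step 5 | (1S,2S,3R,4R,6S)-4-(3-chloroprop-1-en-2-yl)-1-methyl-7-oxabicyclo[4.1.0]heptane-2,3-diyl bis[(2Z)-2-methylbut-2-enoate] | C=C(CCl)[C@H]1C[C@@H]2O[C@]2(C)[C@@H](OC(=O)/C(C)=C\C)[C@@H]1OC(=O)/C(C)=C\C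
F2 | step 6 | (3′R)-epimer of 11, 4-[(3R)-3-hydroxy-6-methylhepta-1,5-dien-2-yl] analogue | C=C([C@@H](CC=C(C)C)O)[C@H]1C[C@@H]2O[C@]2(C)[C@@H](OC(=O)/C(C)=C\C)[C@@H]1OC(=O)/C(C)=C\C
F3 | step 6 | (3′S)-4-nitrobenzoate of 11 | C=C([C@H](CC=C(C)C)OC(=O)c3ccc(cc3)[N+](=O)[O-])[C@H]1C[C@@H]2O[C@]2(C)[C@@H](OC(=O)/C(C)=C\C)[C@@H]1OC(=O)/C(C)=C\C
F4 | step 7 | tert-butyl carbonate of 11 at O-3′ | C=C([C@H](CC=C(C)C)OC(=O)OC(C)(C)C)[C@H]1C[C@@H]2O[C@]2(C)[C@@H](OC(=O)/C(C)=C\C)[C@@H]1OC(=O)/C(C)=C\C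
F5 | step 7 | cyclic iodocarbonate, (4R,6S)-4-(2-iodopropan-2-yl)-2-oxo-1,3-dioxan-6-yl unit on C2′ | C=C([C@@H]3C[C@H](C(C)(C)I)OC(=O)O3)[C@H]1C[C@@H]2O[C@]2(C)[C@@H](OC(=O)/C(C)=C\C)[C@@H]1OC(=O)/C(C)=C\C
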